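## Plan

1. Hardest point: C2 is a tertiary, allylic aryl-ether stereocentre. The usual chromene closures (oxa-6π of an o-quinone methide, propargyl Claisen, cyclodehydration) all make C2 planar, so in this route no bond at C2 is made or broken once it is set.
2. Cuts: O1–C8a (aryl C–O), the C3=C4 π bond (back to CH2–CH2), C4–C4a (sp3–sp2 coupling), and the chalcone Cα=Cβ (aldol condensation).
3. Enabling feature: in ring A, C5–OH and C8–OH stand para (a hydroquinone), C6 carries a chelating acyl group next to C5, and O1 sits on C8a. In the derived quinone, C8a–H is the β-carbon of the C5(=O)–C4a=C8a enone and C4–H2 is vinylogously acidic through C4a=C8a–C8=O, so ring A can serve twice as its own oxidant.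
4. Forward: a side-chain diol (4 steps from geraniol) and an iodochalcone (3 steps) are joined at C4–C4a. Oxidation to the quinone lets the C2 hydroxyl close the pyran ring on C8a–H. A proton-relay redox isomerisation of the chromanquinone then moves two H from C3/C4 to O5/O8, giving the chromene and the free hydroquinone without protecting groups.
5. Stereochemistry: C2 comes from Sharpless epoxidation of geraniol with L-(+)-DET, and its C–O bond is carried through unchanged. The E-enone comes from thermodynamic control in the condensation.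

Key step: step 9

Remark: locants O1 and C2–C8a are those of the 2H-chromene of the target and are used for all intermediates. C2 of the target is (S). Its four ligands keep their spatial positions from step 1 on; descriptor changes in between come from CIP ranking only.
Remark: steps 8–10 are run under argon. Step 10 and all handling of the target exclude light, because 2H-chromenes ring-open photochemically and would racemise.

## Route

Step 1
Reactants: 1 geraniol
Product: 2 (2S,3S)-2,3-epoxygeraniol
Conditions: Ti(OiPr)4 (5 mol %), L-(+)-DET (7 mol %), t-BuOOH (decane), 4 Å MS, CH2Cl2, −20 °C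
Reagents that add atoms: tert-butyl hydroperoxide, CC(C)(C)OO
Why: In the Sharpless asymmetric epoxidation the allylic hydroxyl binds the Ti–tartrate complex, so only the C2=C3 alkene reacts and L-(+)-DET directs oxygen to the face that gives the (2S,3S)-epoxide, whose quaternary C–O bond becomes C2–O1 of the target.

Step 2
Reactants: 2 (2S,3S)-2,3-epoxygeraniol
Product: 3 [(2S,3S)-3-(4-hydroxy-4-methylpentyl)-3-methyloxiran-2-yl]methanol
Conditions: Co(acac)2 (10 mol %), PhSiH3 (2.2 equiv), O2 (1 atm), THF, rt
Reagents that add atoms: dioxygen, O=O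
Why: Mukaiyama hydration (cobalt-hydride H-atom transfer, O2 capture of the tertiary radical, silane reduction of the peroxide) should place the hydroxyl on the more substituted carbon of the only remaining alkene, under neutral conditions that leave the epoxy alcohol intact.

Step 3
Reactants: 3 [(2S,3S)-3-(4-hydroxy-4-methylpentyl)-3-methyloxiran-2-yl]methanol
Product: 4 5-[(2S,3R)-3-(iodomethyl)-2-methyloxiran-2-yl]-2-methylpentan-2-ol
Conditions: I2, PPh3, imidazole, CH2Cl2, 0 °C, dark
Reagents that add atoms: iodine, II
Why: Appel-type iodination should convert only the primary alcohol, since the tertiary alcohol is too hindered for SN2 displacement at 0 °C and the epoxide is inert to the imidazole-buffered reagent (the CH carbon becomes R by CIP rank only).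

Step 4
Reactants: 4 5-[(2S,3R)-3-(iodomethyl)-2-methyloxiran-2-yl]-2-methylpentan-2-ol
Product: 5 (6S)-2,6-dimethyloct-7-ene-2,6-diol
Conditions: Zn dust, EtOH, reflux; aq NH4Cl work-up
Reagents that add atoms: none
Why: Zinc insertion into the C–I bond and β-elimination (reductive opening of a 2,3-epoxy iodide) break the secondary C–O bond, so the tertiary C–O bond and its configuration are retained in the vinyl carbinol.

Step 5
Reactants: 6 1-(2-hydroxy-5-methoxyphenyl)ethan-1-one
Product: 7 1-(2-hydroxy-3-iodo-5-methoxyphenyl)ethan-1-one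
Conditions: NIS (1.05 equiv), TFA (cat.), MeCN, rt
Reagents that add atoms: N-iodosuccinimide, O=C1CCC(=O)N1I
Why: Electrophilic aromatic iodination should go ortho to the free phenol (its para position is blocked), at the one free ring carbon that is meta to the acetyl group and so not deactivated by it.

Step 6
Reactants: 7 1-(2-hydroxy-3-iodo-5-methoxyphenyl)ethan-1-one
Product: 8 1-(2,5-dihydroxy-3-iodophenyl)ethan-1-one
Conditions: BBr3 (3 equiv), CH2Cl2, −78 °C to rt; H2O
Reagents that add atoms: none
Why: BBr3 ether cleavage frees the second hydroquinone oxygen at a stage where no acid-sensitive group is present.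

Step 7
Reactants: 8 1-(2,5-dihydroxy-3-iodophenyl)ethan-1-one; 9 4-hydroxybenzaldehyde
Product: 10 (E)-1-(2,5-dihydroxy-3-iodophenyl)-3-(4-hydroxyphenyl)prop-2-en-1-one
Conditions: dry HCl (sat.), EtOH, 0 °C to rt
Reagents that add atoms: none
Why: The acid-catalysed Claisen–Schmidt condensation tolerates free phenols, and loss of water from the aldol under equilibrating conditions gives the E-enone.

Step 8
Reactants: 5 (6S)-2,6-dimethyloct-7-ene-2,6-diol; 10 (E)-1-(2,5-dihydroxy-3-iodophenyl)-3-(4-hydroxyphenyl)prop-2-en-1-one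
Product: 12 (E)-1-{3-[(3S)-3,7-dihydroxy-3,7-dimethyloctyl]-2,5-dihydroxyphenyl}-3-(4-hydroxyphenyl)prop-2-en-1-one, via B-alkyl-9-BBN borane 11 (not isolated)
Conditions: 5, 9-BBN (3.3 equiv), THF, 0 °C to rt; then degassed 3 M aq K3PO4, 10, Pd(dppf)Cl2 (5 mol %), DMF, 50 °C, Ar
Reagents that add atoms: none
Why: Anti-Markovnikov hydroboration of the monosubstituted alkene and B-alkyl Suzuki–Miyaura coupling form C4–C4a; free hydroxyls only consume extra borane and base, residual B–H is destroyed by the aqueous base before the enone is added, and the stereocentre is not involved.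

Step 9
Reactants: 12 (E)-1-{3-[(3S)-3,7-dihydroxy-3,7-dimethyloctyl]-2,5-dihydroxyphenyl}-3-(4-hydroxyphenyl)prop-2-en-1-one
Product: 15 (2S)-2-(4-hydroxy-4-methylpentyl)-6-[(E)-3-(4-hydroxyphenyl)prop-2-enoyl]-2-methyl-3,4-dihydro-2H-chromene-5,8-dione, via acylquinone 13 (not isolated), via chroman hydroquinone 14 (not isolated)
Conditions: DDQ (1.0 equiv), MeCN (2 mM), 4 Å MS, 0 °C; Zn(OTf)2 (20 mol %), rt; DDQ (1.05 equiv), 0 °C
Reagents that add atoms: none
Why: DDQ takes the C5/C8 hydroquinone to acylquinone 13, in which Zn(II) chelated between O5 and the C6 acyl oxygen activates the C5(=O)–C4a=C8a enone, so the C2 tertiary hydroxyl adds to C8a–H, enolisation re-aromatises the adduct to 14, and the second equivalent of DDQ (or 13 by redox exchange) oxidises 14 to 15. The closest known reaction types are the one-flask oxidation/conjugate addition/re-oxidation of acylhydroquinones with heteronucleophiles and the intramolecular addition of side-chain alcohols to quinone ring carbons that gives chromans. The pyran ring closes 6-endo-trig by O1–C8a bond formation. No stereocentre is created, and C2 passes through untouched because only its O–H bond, never its C–O bond, reacts. Selectivity is needed against C7 (the most electrophilic carbon), C4a (5-exo spiro attack) and the remote side-chain hydroxyl. The three-atom tether cannot reach C7, which high dilution and sieves shield from intermolecular attack; the spiro adduct cannot aromatise and reverts; and the remote hydroxyl would need a ten-membered ring.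

Step 10
Reactants: 15 (2S)-2-(4-hydroxy-4-methylpentyl)-6-[(E)-3-(4-hydroxyphenyl)prop-2-enoyl]-2-methyl-3,4-dihydro-2H-chromene-5,8-dione
Product: 17 (E)-1-[(2S)-5,8-dihydroxy-2-(4-hydroxy-4-methylpentyl)-2-methyl-2H-chromen-6-yl]-3-(4-hydroxyphenyl)prop-2-en-1-one (target), via o-quinone methide 16 (not isolated)
Conditions: Zn(OTf)2 (20 mol %), Et3N (20 mol %), degassed MeCN (2 mM), rt to 40 °C, dark, Ar; aq citric acid
Reagents that add atoms: none
Why: Proposed new method: in 15 the C4–H bonds are vinylogously acidic (C4–C4a=C8a–C8=O), so Lewis-acid/hindered-amine soft enolisation should give o-quinone methide 16 (C4=C4a–C5=O, C8–OH), whose C3–H is in turn γ to C5=O, and a second proton shift re-aromatises ring A and leaves the C3=C4 double bond. The isomerisation should be downhill, because reducing an acylbenzoquinone to its chelated hydroquinone releases more free energy than dehydrogenating the chroman C3–C4 bond costs, and redox exchange between 17 and unreacted 15 does not change the overall oxidation level and so still funnels to 17. The closest known reaction types are the amine-induced isomerisation of prenylquinones to chromenols through o-quinone methides and the quinone → quinone methide → dehydrocatechol side-chain desaturation. C2 carries no hydrogen and its C–O bond is outside the proton relay, so the configuration is retained. The hindered amine cannot add to C7, and its substoichiometric amount leaves most of the B-ring phenol un-ionised.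

## Compound list

1 | geraniol, (2E)-3,7-dimethylocta-2,6-dien-1-ol | CC(C)=CCC/C(C)=C/CO | starting material
2 | (2S,3S)-2,3-epoxygeraniol, [(2S,3S)-3-methyl-3-(4-methylpent-3-en-1-yl)oxiran-2-yl]methanol | CC(C)=CCC[C@]1(C)O[C@H]1CO | intermediate
3 | [(2S,3S)-3-(4-hydroxy-4-methylpentyl)-3-methyloxiran-2-yl]methanol | CC(C)(O)CCC[C@]1(C)O[C@H]1CO | intermediate
4 | 5-[(2S,3R)-3-(iodomethyl)-2-methyloxiran-2-yl]-2-methylpentan-2-ol | CC(C)(O)CCC[C@]1(C)O[C@H]1CI | intermediate
5 | (6S)-2,6-dimethyloct-7-ene-2,6-diol | CC(C)(O)CCC[C@@](O)(C)C=C | intermediate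
6 | 1-(2-hydroxy-5-methoxyphenyl)ethan-1-one | CC(=O)c1cc(OC)ccc1O | starting material
7 | 1-(2-hydroxy-3-iodo-5-methoxyphenyl)ethan-1-one | CC(=O)c1cc(OC)cc(I)c1O | intermediate
8 | 1-(2,5-dihydroxy-3-iodophenyl)ethan-1-one | CC(=O)c1cc(O)cc(I)c1O | intermediate
9 | 4-hydroxybenzaldehyde | O=Cc1ccc(O)cc1 | starting material
10 | (E)-1-(2,5-dihydroxy-3-iodophenyl)-3-(4-hydroxyphenyl)prop-2-en-1-one | O=C(/C=C/c1ccc(O)cc1)c1cc(O)cc(I)c1O | intermediate
11 | (6R)-8-(9-borabicyclo[3.3.1]nonan-9-yl)-2,6-dimethyloctane-2,6-diol (same spatial arrangement as 5) | CC(C)(O)CCC[C@@](O)(C)CCB1C2CCCC1CCC2 | intermediate (not isolated)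
12 | (E)-1-{3-[(3S)-3,7-dihydroxy-3,7-dimethyloctyl]-2,5-dihydroxyphenyl}-3-(4-hydroxyphenyl)prop-2-en-1-one | CC(C)(O)CCC[C@@](O)(C)CCc1cc(O)cc(C(=O)/C=C/c2ccc(O)cc2)c1O | intermediate
13 | 2-[(3S)-3,7-dihydroxy-3,7-dimethyloctyl]-6-[(E)-3-(4-hydroxyphenyl)prop-2-enoyl]cyclohexa-2,5-diene-1,4-dione | CC(C)(O)CCC[C@@](O)(C)CCC1=CC(=O)C=C(C(=O)/C=C/c2ccc(O)cc2)C1=O | intermediate (not isolated)
14 | (E)-1-[(2S)-5,8-dihydroxy-2-(4-hydroxy-4-methylpentyl)-2-methyl-3,4-dihydro-2H-chromen-6-yl]-3-(4-hydroxyphenyl)prop-2-en-1-one | CC(C)(O)CCC[C@@]1(C)CCc2c(O)c(C(=O)/C=C/c3ccc(O)cc3)cc(O)c2O1 | intermediate (not isolated)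
15 | (2S)-2-(4-hydroxy-4-methylpentyl)-6-[(E)-3-(4-hydroxyphenyl)prop-2-enoyl]-2-methyl-3,4-dihydro-2H-chromene-5,8-dione | CC(C)(O)CCC[C@@]1(C)CCC2=C(O1)C(=O)C=C(C(=O)/C=C/c3ccc(O)cc3)C2=O | intermediate
16 | (2S)-8-hydroxy-2-(4-hydroxy-4-methylpentyl)-6-[(E)-3-(4-hydroxyphenyl)prop-2-enoyl]-2-methyl-2,3-dihydro-5H-chromen-5-one (o-quinone methide, C4=C4a) | CC(C)(O)CCC[C@@]1(C)CC=C2C(=O)C(C(=O)/C=C/c3ccc(O)cc3)=CC(O)=C2O1 | intermediate (not isolated)
17 | (E)-1-[(2S)-5,8-dihydroxy-2-(4-hydroxy-4-methylpentyl)-2-methyl-2H-chromen-6-yl]-3-(4-hydroxyphenyl)prop-2-en-1-one | CC(C)(O)CCC[C@@]1(C)C=Cc2c(O)c(C(=O)/C=C/c3ccc(O)cc3)cc(O)c2O1 | target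

## Step count and risks

Total steps: 10. Longest linear sequence: 7 (steps 1–4 and 8–10).

**Step 10 (proposed new method).** The vinylogous deprotonation at C4 may be slower than intermolecular conjugate addition to C7 of the acylquinone, or slower than [4+2] dimerisation of the o-quinone methide. The fallback is the known dehydrogenation of a chroman on a protected hydroquinone; it sets out from 15 and returns at 17. Compound 15 is reduced with aqueous Na2S2O4 to 14. Ac2O/pyridine at 0 °C acetylates the two non-chelated phenols to the chroman diacetate F1. DDQ in refluxing benzene abstracts hydride from C4 (the cation is stabilised by O1 and C5–OH) and gives the chromene diacetate F2. Degassed K2CO3/MeOH at 0 °C removes both acetates and gives 17.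

**Step 9 (key step).** The quinone may tautomerise prematurely to a side-chain alkene, it may be consumed by hydration or oligomerisation at C7, or the reaction may stall at the reversible spiro adduct. The fallback replaces C–H oxygenation by ipso substitution at a carbon that already bears oxygen; it sets out from 9 and 11 and returns at 15. Purchased 1-(2-hydroxy-4,5-dimethoxyphenyl)ethan-1-one F3 is iodinated with NIS between OH and OMe to the iodoketone F4. This is condensed with 9 (HCl/EtOH) to the dimethoxy iodochalcone F5, which is coupled with 11 as in step 8 to the dimethoxy chalcone F6. CAN in aqueous MeCN at 0 °C oxidatively demethylates the para hydroxy/methoxy pair of the electron-rich ring A to the 2-methoxyquinone F7. Catalytic CSA in CH2Cl2 then exchanges the vinylogous-ester methoxy group on C8a for the tethered tertiary hydroxyl by addition–elimination. This exchange needs no re-oxidation, fixes the site of attack, and gives 15.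

**Step 8.** Transmetalation may be sluggish, protodeboronation or β-hydride elimination may compete with a multiply deprotonated, electron-rich aryl iodide, and the hydroquinone may be oxidised by air in base. The fallback is Heck arylation and hydrogenation before the enone is present; it sets out from 5 and 8 and returns at 12. Pd(OAc)2/P(o-tol)3/Et3N in MeCN at 80 °C couples 8 with the vinyl group of 5 to the E-styrenyl carbinol F8. H2 over Pd/C in EtOAc saturates the alkene to the alkylated ketone F9. Claisen–Schmidt condensation with 9 in degassed KOH/EtOH gives 12.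

## Further compounds

F1 | step 10 | (E)-chroman chalcone 8-O,4''-O-diacetate of 14 (C5–OH free) | CC(C)(O)CCC[C@@]1(C)CCc2c(O)c(C(=O)/C=C/c3ccc(OC(C)=O)cc3)cc(OC(C)=O)c2O1
F2 | step 10 | (E)-chromene chalcone 8-O,4''-O-diacetate of 17 (C5–OH free) | CC(C)(O)CCC[C@@]1(C)C=Cc2c(O)c(C(=O)/C=C/c3ccc(OC(C)=O)cc3)cc(OC(C)=O)c2O1
F3 | step 9 | 1-(2-hydroxy-4,5-dimethoxyphenyl)ethan-1-one (purchased) | CC(=O)c1cc(OC)c(OC)cc1O
F4 | step 9 | 1-(2-hydroxy-3-iodo-4,5-dimethoxyphenyl)ethan-1-one | CC(=O)c1cc(OC)c(OC)c(I)c1O
F5 | step 9 | (E)-1-(2-hydroxy-3-iodo-4,5-dimethoxyphenyl)-3-(4-hydroxyphenyl)prop-2-en-1-one | O=C(/C=C/c1ccc(O)cc1)c1cc(OC)c(OC)c(I)c1O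
F6 | step 9 | (E)-1-{3-[(3S)-3,7-dihydroxy-3,7-dimethyloctyl]-2-hydroxy-4,5-dimethoxyphenyl}-3-(4-hydroxyphenyl)prop-2-en-1-one | CC(C)(O)CCC[C@@](O)(C)CCc1c(OC)c(OC)cc(C(=O)/C=C/c2ccc(O)cc2)c1O
F7 | step 9 | 3-[(3S)-3,7-dihydroxy-3,7-dimethyloctyl]-5-[(E)-3-(4-hydroxyphenyl)prop-2-enoyl]-2-methoxycyclohexa-2,5-diene-1,4-dione | CC(C)(O)CCC[C@@](O)(C)CCC1=C(OC)C(=O)C=C(C(=O)/C=C/c2ccc(O)cc2)C1=O
F8 | step 8 | 1-{3-[(1E,3S)-3,7-dihydroxy-3,7-dimethyloct-1-en-1-yl]-2,5-dihydroxyphenyl}ethan-1-one | CC(C)(O)CCC[C@@](O)(C)/C=C/c1cc(O)cc(C(C)=O)c1O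
F9 | step 8 | 1-{3-[(3S)-3,7-dihydroxy-3,7-dimethyloctyl]-2,5-dihydroxyphenyl}ethan-1-one | CC(C)(O)CCC[C@@](O)(C)CCc1cc(O)cc(C(C)=O)c1O
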